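**Retrosynthetic overview**

- Numbering: C1 is the butenolide carbonyl, C2=C3 carries C25H2OH, C4 is the carbinol carbon, then C5H2 and C6=C7, with C24H2OH on C7 and the chain from C8 onward. The route rests on one feature: the C4 oxygen and C24 lie cis across the C6=C7 alkene, so O–C4–C5–C6=C7–C24 can be tied into a temporary six-membered 5,6-dihydropyran-2-one ring with C24 as the carbonyl.
- The butenolide is closed last by an intramolecular Horner–Wadsworth–Emmons reaction of a C4–O phosphonoacetate onto a C3 ketone. C3 and C25 come from the dioxolane of glyceraldehyde, and the C4 and C24 hydroxyls come from hydride opening of the δ-lactone.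
- The δ-lactone comes from a copper–bisphosphine-catalysed asymmetric vinylogous aldol reaction with in situ lactonisation between the racemic 2-vinyl ester 12 and (S)-glyceraldehyde acetonide 13. This forms the C4–C5 and O–C24 bonds and sets C4 and the 6Z geometry.
- Ester 12 comes from α-alkylation of the methyl crotonate dienolate with homoallylic iodide 9. Iodide 9 comes from alkyne 4 by Cp2ZrCl2-catalysed carboalumination and ethylene oxide trapping, and alkyne 4 from dihydro-β-ionone.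
- Ring order: the cyclohexene ring is bought, the δ-lactone ring is formed in step 5 and opened in step 6, and the butenolide ring is formed in step 12.

Key step: step 5

Assumption: (R)-DTBM-SEGPHOS is taken as the ligand antipode whose facial preference at the aldehyde agrees with the Felkin preference of 13 (giving 4R); if the sense proves opposite, the (S)-ligand takes its place with nothing else changed.

**Route**

Step 1
Reactants: 1 dihydro-β-ionone
Product: 4 2-(but-3-yn-1-yl)-1,3,3-trimethylcyclohex-1-ene, via lithium enolate 2 (not isolated), via enol diethyl phosphate 3 (not isolated)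
Conditions: LiN(iPr)2 (1.1 equiv), THF, −78 °C; ClP(O)(OEt)2, −78 °C to rt; then LiN(iPr)2 (2.3 equiv), −78 °C to rt; aq. NH4Cl
Reagents that add atoms: none
Why: LiN(iPr)2 deprotonates the methyl group kinetically, the enolate is O-phosphorylated, and two further equivalents of amide eliminate diethyl phosphate and hold the product as its acetylide (Negishi conversion of a methyl ketone into a terminal alkyne), while the tetrasubstituted ring alkene stays untouched.

Step 2
Reactants: 4 2-(but-3-yn-1-yl)-1,3,3-trimethylcyclohex-1-ene; 5 ethylene oxide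
Product: 8 (3E)-4-methyl-6-(2,6,6-trimethylcyclohex-1-en-1-yl)hex-3-en-1-ol, via alkenyl(dimethyl)alane 6 (not isolated), via lithium alkenylaluminate 7 (not isolated)
Conditions: Me3Al (2 equiv), Cp2ZrCl2 (25 mol%), CH2Cl2, rt; volatiles removed, hexane; n-BuLi, 0 °C; then 5, THF, −30 °C to rt; aq. KNaC4H4O6
Reagents that add atoms: trimethylaluminium, C[Al](C)C
Why: Negishi Cp2ZrCl2-catalysed carboalumination adds methyl and aluminium cis across the alkyne with aluminium at the terminal carbon, which fixes the E geometry of the trisubstituted alkene, and the butyl-activated alanate opens ethylene oxide with retention at the alkenyl carbon.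

Step 3
Reactants: 8 (3E)-4-methyl-6-(2,6,6-trimethylcyclohex-1-en-1-yl)hex-3-en-1-ol
Product: 9 2-[(3E)-6-iodo-3-methylhex-3-en-1-yl]-1,3,3-trimethylcyclohex-1-ene
Conditions: I2, PPh3, imidazole, CH2Cl2, 0 °C to rt
Reagents that add atoms: iodine, II
Why: The Garegg–Samuelsson variant of the Appel reaction turns the primary alcohol into an alkoxyphosphonium ion that iodide displaces by SN2, with no effect on the alkenes.

Step 4
Reactants: 9 2-[(3E)-6-iodo-3-methylhex-3-en-1-yl]-1,3,3-trimethylcyclohex-1-ene; 10 methyl crotonate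
Product: 12 methyl (5E)-2-ethenyl-6-methyl-8-(2,6,6-trimethylcyclohex-1-en-1-yl)oct-5-enoate (racemic), via lithium dienolate 11 (not isolated)
Conditions: 10 (1.5 equiv), LiN(iPr)2, HMPA, THF, −78 °C; then 9, −78 to −20 °C
Reagents that add atoms: none
Why: Deconjugative α-alkylation of an extended ester enolate: the lithium dienolate of methyl crotonate, kept from self-condensation by HMPA, reacts with the primary iodide at its α-carbon by SN2 and leaves the β,γ-alkene as the vinyl group; the new C7 centre is racemic and is erased in step 5.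

Step 5
Reactants: 12 methyl (5E)-2-ethenyl-6-methyl-8-(2,6,6-trimethylcyclohex-1-en-1-yl)oct-5-enoate (racemic); 13 (S)-glyceraldehyde acetonide
Product: 16 (6R)-6-[(4S)-2,2-dimethyl-1,3-dioxolan-4-yl]-3-[(3E)-4-methyl-6-(2,6,6-trimethylcyclohex-1-en-1-yl)hex-3-en-1-yl]-5,6-dihydro-2H-pyran-2-one, via copper dienolate 14 (not isolated), via copper aldolate 15 (not isolated)
Conditions: 13 (1.5 equiv), [Cu(MeCN)4]PF6 (5 mol%), (R)-DTBM-SEGPHOS (6 mol%), Et3N (20 mol%), THF, 0 °C to rt
Reagents that add atoms: none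
Why: The cationic monovalent-copper–bisphosphine complex binds the vinyl group of 12 and lets the amine remove the doubly activated C7–H, which erases the C7 stereocentre (so racemic 12 converges) and gives copper dienolate 14; its terminal carbon C5 adds to the aldehyde carbon of 13 to form C4–C5 and the conjugated enoate, the closest known reaction type being the direct catalytic asymmetric vinylogous aldol reaction of simpler β,γ-unsaturated esters with aldehydes under the same copper–bisphosphine catalysis, which also ends in α,β-unsaturated δ-lactones. The ring closes by 6-exo-trig acyl substitution of the copper alkoxide 15 on the C24 ester, and the expelled methoxide serves as base for the next turnover. C4 is set by the bisphosphine pocket on copper through the choice of aldehyde face, and the polar Felkin–Anh preference of the dioxolane stereocentre of 13 points the same way (anti adduct, 4R). The step needs γ- over α-attack, which is secured because α-attack would build a crowded quaternary centre reversibly whereas the γ-adduct is drained irreversibly by lactonisation. It also needs C24 cis to C5 across C6=C7, which is secured because only that isomer can lactonise, so 16 carries the 6Z geometry in its ring and is separable from any open-chain isomer.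

Step 6
Reactants: 16 (6R)-6-[(4S)-2,2-dimethyl-1,3-dioxolan-4-yl]-3-[(3E)-4-methyl-6-(2,6,6-trimethylcyclohex-1-en-1-yl)hex-3-en-1-yl]-5,6-dihydro-2H-pyran-2-one
Product: 18 (2Z,5R)-5-[(4S)-2,2-dimethyl-1,3-dioxolan-4-yl]-2-[(3E)-4-methyl-6-(2,6,6-trimethylcyclohex-1-en-1-yl)hex-3-en-1-yl]pent-2-ene-1,5-diol, via lactol 17 (not isolated)
Conditions: iBu2AlH (4 equiv), CH2Cl2, −78 to 0 °C; aq. KNaC4H4O6
Reagents that add atoms: none
Why: Lactone-to-diol reduction: iBu2AlH adds to the lactone carbonyl to give lactol 17, whose ring-opened enal form is reduced in a 1,2-sense to the allylic alcohol, so the ring geometry is carried over as 6Z and C4 is untouched; the isopropylidene acetal is stable to the hydride below 0 °C.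

Step 7
Reactants: 18 (2Z,5R)-5-[(4S)-2,2-dimethyl-1,3-dioxolan-4-yl]-2-[(3E)-4-methyl-6-(2,6,6-trimethylcyclohex-1-en-1-yl)hex-3-en-1-yl]pent-2-ene-1,5-diol
Product: 19 (1R,3Z,7E)-4-{[tert-butyl(diphenyl)silyl]oxymethyl}-1-[(4S)-2,2-dimethyl-1,3-dioxolan-4-yl]-8-methyl-10-(2,6,6-trimethylcyclohex-1-en-1-yl)deca-3,7-dien-1-ol
Conditions: TBDPSCl (1.05 equiv), imidazole, CH2Cl2, 0 °C
Reagents that add atoms: tert-butyl(chloro)diphenylsilane, CC(C)(C)[Si](Cl)(c1ccccc1)c1ccccc1
Why: Selective protection: silylation of the unhindered primary allylic C24 hydroxyl is much faster than that of the secondary C4 hydroxyl flanked by the dioxolane, and the tert-butyldiphenylsilyl group is chosen because it survives the acid of step 9.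

Step 8
Reactants: 19 (1R,3Z,7E)-4-{[tert-butyl(diphenyl)silyl]oxymethyl}-1-[(4S)-2,2-dimethyl-1,3-dioxolan-4-yl]-8-methyl-10-(2,6,6-trimethylcyclohex-1-en-1-yl)deca-3,7-dien-1-ol
Product: 20 (1R,3Z,7E)-4-{[tert-butyl(diphenyl)silyl]oxymethyl}-1-[(4S)-2,2-dimethyl-1,3-dioxolan-4-yl]-8-methyl-10-(2,6,6-trimethylcyclohex-1-en-1-yl)deca-3,7-dien-1-yl (diethoxyphosphoryl)acetate
Conditions: (EtO)2P(O)CH2CO2H, DCC, DMAP (cat.), CH2Cl2, 0 °C to rt
Reagents that add atoms: diethylphosphonoacetic acid, OC(=O)CP(=O)(OCC)OCC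
Why: Steglich esterification acylates the remaining secondary hydroxyl at oxygen, so C4 keeps its configuration.

Step 9
Reactants: 20 (1R,3Z,7E)-4-{[tert-butyl(diphenyl)silyl]oxymethyl}-1-[(4S)-2,2-dimethyl-1,3-dioxolan-4-yl]-8-methyl-10-(2,6,6-trimethylcyclohex-1-en-1-yl)deca-3,7-dien-1-yl (diethoxyphosphoryl)acetate
Product: 21 (2S,3R,5Z,9E)-6-{[tert-butyl(diphenyl)silyl]oxymethyl}-1,2-dihydroxy-10-methyl-12-(2,6,6-trimethylcyclohex-1-en-1-yl)dodeca-5,9-dien-3-yl (diethoxyphosphoryl)acetate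
Conditions: AcOH/THF/H2O (3:1:1), 40 °C
Reagents that add atoms: none
Why: Acid-catalysed hydrolysis of the terminal isopropylidene acetal; the silyl ether, the phosphonate and the alkenes are stable to aqueous acetic acid, and the weak acid and moderate temperature keep 1,2-acyl shift from the C4 oxygen slow.

Step 10
Reactants: 21 (2S,3R,5Z,9E)-6-{[tert-butyl(diphenyl)silyl]oxymethyl}-1,2-dihydroxy-10-methyl-12-(2,6,6-trimethylcyclohex-1-en-1-yl)dodeca-5,9-dien-3-yl (diethoxyphosphoryl)acetate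
Product: 22 (2S,3R,5Z,9E)-1-{[tert-butyl(dimethyl)silyl]oxy}-6-{[tert-butyl(diphenyl)silyl]oxymethyl}-2-hydroxy-10-methyl-12-(2,6,6-trimethylcyclohex-1-en-1-yl)dodeca-5,9-dien-3-yl (diethoxyphosphoryl)acetate
Conditions: TBSCl (1.1 equiv), imidazole, CH2Cl2, −20 to 0 °C
Reagents that add atoms: tert-butyl(chloro)dimethylsilane, CC(C)(C)[Si](C)(C)Cl
Why: Primary-selective silylation at low temperature protects C25–OH and leaves the secondary C3 hydroxyl free for oxidation.

Step 11
Reactants: 22 (2S,3R,5Z,9E)-1-{[tert-butyl(dimethyl)silyl]oxy}-6-{[tert-butyl(diphenyl)silyl]oxymethyl}-2-hydroxy-10-methyl-12-(2,6,6-trimethylcyclohex-1-en-1-yl)dodeca-5,9-dien-3-yl (diethoxyphosphoryl)acetate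
Product: 23 (3R,5Z,9E)-1-{[tert-butyl(dimethyl)silyl]oxy}-6-{[tert-butyl(diphenyl)silyl]oxymethyl}-10-methyl-2-oxo-12-(2,6,6-trimethylcyclohex-1-en-1-yl)dodeca-5,9-dien-3-yl (diethoxyphosphoryl)acetate
Conditions: Dess–Martin periodinane, CH2Cl2, 0 °C to rt
Reagents that add atoms: none
Why: Dess–Martin oxidation converts the secondary alcohol into the C3 ketone under non-basic conditions, so the now enolisable C4 centre is not epimerised; this also removes the dioxolane-derived stereocentre.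

Step 12
Reactants: 23 (3R,5Z,9E)-1-{[tert-butyl(dimethyl)silyl]oxy}-6-{[tert-butyl(diphenyl)silyl]oxymethyl}-10-methyl-2-oxo-12-(2,6,6-trimethylcyclohex-1-en-1-yl)dodeca-5,9-dien-3-yl (diethoxyphosphoryl)acetate
Product: 24 (5R)-4-({[tert-butyl(dimethyl)silyl]oxy}methyl)-5-[(2Z,6E)-3-{[tert-butyl(diphenyl)silyl]oxymethyl}-7-methyl-9-(2,6,6-trimethylcyclohex-1-en-1-yl)nona-2,6-dien-1-yl]furan-2(5H)-one
Conditions: LiCl, iPr2NEt, MeCN, 0 °C to rt
Reagents that add atoms: none
Why: Intramolecular Horner–Wadsworth–Emmons reaction under Masamune–Roush conditions: the lithium-chelated phosphonate is deprotonated by the amine, adds to the C3 ketone in a five-membered closure and eliminates diethyl phosphate to give the C2=C3 alkene, whose cis geometry is fixed by the ring; the weak base is chosen to leave the C4–H alone.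

Step 13
Reactants: 24 (5R)-4-({[tert-butyl(dimethyl)silyl]oxy}methyl)-5-[(2Z,6E)-3-{[tert-butyl(diphenyl)silyl]oxymethyl}-7-methyl-9-(2,6,6-trimethylcyclohex-1-en-1-yl)nona-2,6-dien-1-yl]furan-2(5H)-one
Product: 25 (6Z)-neomanoalide, (5R)-4-(hydroxymethyl)-5-[(2Z,6E)-3-(hydroxymethyl)-7-methyl-9-(2,6,6-trimethylcyclohex-1-en-1-yl)nona-2,6-dien-1-yl]furan-2(5H)-one
Conditions: HF·pyridine, pyridine, THF, 0 °C to rt
Reagents that add atoms: none
Why: Global desilylation: HF·pyridine cleaves both primary silyl ethers through Si–F bond formation in an acidic, non-nucleophilic medium that should neither deprotonate the butenolide at C4 nor disturb the alkenes.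

**Compound list**

1 | dihydro-β-ionone, 4-(2,6,6-trimethylcyclohex-1-en-1-yl)butan-2-one | CC(=O)CCC1=C(C)CCCC1(C)C | starting material
2 | lithium 4-(2,6,6-trimethylcyclohex-1-en-1-yl)but-1-en-2-olate (formed in the flask) | C=C(O[Li])CCC1=C(C)CCCC1(C)C | intermediate
3 | diethyl 4-(2,6,6-trimethylcyclohex-1-en-1-yl)but-1-en-2-yl phosphate (formed in the flask) | C=C(OP(=O)(OCC)OCC)CCC1=C(C)CCCC1(C)C | intermediate
4 | 2-(but-3-yn-1-yl)-1,3,3-trimethylcyclohex-1-ene | C#CCCC1=C(C)CCCC1(C)C | intermediate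
5 | ethylene oxide | C1CO1 | starting material
6 | dimethyl[(1E)-2-methyl-4-(2,6,6-trimethylcyclohex-1-en-1-yl)but-1-en-1-yl]alumane (formed in the flask) | C[Al](C)/C=C(\C)CCC1=C(C)CCCC1(C)C | intermediate
7 | lithium butyl(dimethyl)[(1E)-2-methyl-4-(2,6,6-trimethylcyclohex-1-en-1-yl)but-1-en-1-yl]aluminate (formed in the flask) | [Li+].CCCC[Al-](C)(C)/C=C(\C)CCC1=C(C)CCCC1(C)C | intermediate
8 | (3E)-4-methyl-6-(2,6,6-trimethylcyclohex-1-en-1-yl)hex-3-en-1-ol | OCC/C=C(\C)CCC1=C(C)CCCC1(C)C | intermediate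
9 | 2-[(3E)-6-iodo-3-methylhex-3-en-1-yl]-1,3,3-trimethylcyclohex-1-ene | ICC/C=C(\C)CCC1=C(C)CCCC1(C)C | intermediate
10 | methyl crotonate, methyl (2E)-but-2-enoate | C/C=C/C(=O)OC | starting material
11 | lithium 1-methoxybuta-1,3-dien-1-olate (formed in the flask) | C=CC=C(OC)O[Li] | intermediate
12 | methyl (5E)-2-ethenyl-6-methyl-8-(2,6,6-trimethylcyclohex-1-en-1-yl)oct-5-enoate, racemic | C=CC(CC/C=C(\C)CCC1=C(C)CCCC1(C)C)C(=O)OC | intermediate
13 | (S)-glyceraldehyde acetonide, (4S)-2,2-dimethyl-1,3-dioxolane-4-carbaldehyde | O=C[C@@H]1COC(C)(C)O1 | starting material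
14 | copper dienolate of 12, bisphosphine on copper not drawn (formed in the flask) | C=CC(CC/C=C(\C)CCC1=C(C)CCCC1(C)C)=C(OC)O[Cu] | intermediate
15 | copper alkoxide of methyl (2Z,5R)-5-[(4S)-2,2-dimethyl-1,3-dioxolan-4-yl]-5-hydroxy-2-[(3E)-4-methyl-6-(2,6,6-trimethylcyclohex-1-en-1-yl)hex-3-en-1-yl]pent-2-enoate (formed in the flask) | COC(=O)/C(CC/C=C(\C)CCC1=C(C)CCCC1(C)C)=C\C[C@@H](O[Cu])[C@@H]1COC(C)(C)O1 | intermediate
16 | (6R)-6-[(4S)-2,2-dimethyl-1,3-dioxolan-4-yl]-3-[(3E)-4-methyl-6-(2,6,6-trimethylcyclohex-1-en-1-yl)hex-3-en-1-yl]-5,6-dihydro-2H-pyran-2-one | O=C1O[C@@H]([C@@H]2COC(C)(C)O2)CC=C1CC/C=C(\C)CCC1=C(C)CCCC1(C)C | intermediate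
17 | lactol of 16, (6R)-6-[(4S)-2,2-dimethyl-1,3-dioxolan-4-yl]-3-[(3E)-4-methyl-6-(2,6,6-trimethylcyclohex-1-en-1-yl)hex-3-en-1-yl]-5,6-dihydro-2H-pyran-2-ol, present as its aluminium alkoxide (formed in the flask) | OC1O[C@@H]([C@@H]2COC(C)(C)O2)CC=C1CC/C=C(\C)CCC1=C(C)CCCC1(C)C | intermediate
18 | (2Z,5R)-5-[(4S)-2,2-dimethyl-1,3-dioxolan-4-yl]-2-[(3E)-4-methyl-6-(2,6,6-trimethylcyclohex-1-en-1-yl)hex-3-en-1-yl]pent-2-ene-1,5-diol | OC/C(CC/C=C(\C)CCC1=C(C)CCCC1(C)C)=C\C[C@@H](O)[C@@H]1COC(C)(C)O1 | intermediate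
19 | (1R,3Z,7E)-4-{[tert-butyl(diphenyl)silyl]oxymethyl}-1-[(4S)-2,2-dimethyl-1,3-dioxolan-4-yl]-8-methyl-10-(2,6,6-trimethylcyclohex-1-en-1-yl)deca-3,7-dien-1-ol | CC(C)(C)[Si](OC/C(CC/C=C(\C)CCC1=C(C)CCCC1(C)C)=C\C[C@@H](O)[C@@H]1COC(C)(C)O1)(c1ccccc1)c1ccccc1 | intermediate
20 | (1R,3Z,7E)-4-{[tert-butyl(diphenyl)silyl]oxymethyl}-1-[(4S)-2,2-dimethyl-1,3-dioxolan-4-yl]-8-methyl-10-(2,6,6-trimethylcyclohex-1-en-1-yl)deca-3,7-dien-1-yl (diethoxyphosphoryl)acetate | CC(C)(C)[Si](OC/C(CC/C=C(\C)CCC1=C(C)CCCC1(C)C)=C\C[C@@H](OC(=O)CP(=O)(OCC)OCC)[C@@H]1COC(C)(C)O1)(c1ccccc1)c1ccccc1 | intermediate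
21 | (2S,3R,5Z,9E)-6-{[tert-butyl(diphenyl)silyl]oxymethyl}-1,2-dihydroxy-10-methyl-12-(2,6,6-trimethylcyclohex-1-en-1-yl)dodeca-5,9-dien-3-yl (diethoxyphosphoryl)acetate | CC(C)(C)[Si](OC/C(CC/C=C(\C)CCC1=C(C)CCCC1(C)C)=C\C[C@@H](OC(=O)CP(=O)(OCC)OCC)[C@@H](O)CO)(c1ccccc1)c1ccccc1 | intermediate
22 | (2S,3R,5Z,9E)-1-{[tert-butyl(dimethyl)silyl]oxy}-6-{[tert-butyl(diphenyl)silyl]oxymethyl}-2-hydroxy-10-methyl-12-(2,6,6-trimethylcyclohex-1-en-1-yl)dodeca-5,9-dien-3-yl (diethoxyphosphoryl)acetate | CC(C)(C)[Si](OC/C(CC/C=C(\C)CCC1=C(C)CCCC1(C)C)=C\C[C@@H](OC(=O)CP(=O)(OCC)OCC)[C@@H](O)CO[Si](C)(C)C(C)(C)C)(c1ccccc1)c1ccccc1 | intermediate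
23 | (3R,5Z,9E)-1-{[tert-butyl(dimethyl)silyl]oxy}-6-{[tert-butyl(diphenyl)silyl]oxymethyl}-10-methyl-2-oxo-12-(2,6,6-trimethylcyclohex-1-en-1-yl)dodeca-5,9-dien-3-yl (diethoxyphosphoryl)acetate | CC(C)(C)[Si](OC/C(CC/C=C(\C)CCC1=C(C)CCCC1(C)C)=C\C[C@@H](OC(=O)CP(=O)(OCC)OCC)C(=O)CO[Si](C)(C)C(C)(C)C)(c1ccccc1)c1ccccc1 | intermediate
24 | (5R)-4-({[tert-butyl(dimethyl)silyl]oxy}methyl)-5-[(2Z,6E)-3-{[tert-butyl(diphenyl)silyl]oxymethyl}-7-methyl-9-(2,6,6-trimethylcyclohex-1-en-1-yl)nona-2,6-dien-1-yl]furan-2(5H)-one | CC(C)(C)[Si](OC/C(CC/C=C(\C)CCC1=C(C)CCCC1(C)C)=C\C[C@H]1OC(=O)C=C1CO[Si](C)(C)C(C)(C)C)(c1ccccc1)c1ccccc1 | intermediate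
25 | (6Z)-neomanoalide, (5R)-4-(hydroxymethyl)-5-[(2Z,6E)-3-(hydroxymethyl)-7-methyl-9-(2,6,6-trimethylcyclohex-1-en-1-yl)nona-2,6-dien-1-yl]furan-2(5H)-one | CC1=C(CC/C(C)=C/CC/C(=C/C[C@H]2OC(=O)C=C2CO)CO)C(C)(C)CCC1 | target

**Step count**

Total step count: 13.
Longest linear sequence: 13 steps (1 to 25; compounds 5, 10 and 13 are purchased and enter directly).

**Steps most likely to fail**

1. Step 5 (key step).
   - What may go wrong: soft enolisation of the α-branched ester may be slow. The adduct may form with C24 trans to C5, in which case it cannot lactonise and is lost to the open chain. The ligand and the dioxolane stereocentre may oppose each other and erode facial selectivity at C4.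
   - Fallback, setting out from 9 and 13 and returning at 16: the same lactone would be closed by ring-closing metathesis, so that the ring again fixes the 6Z geometry.
   - Acid part: alkylation of triethyl phosphonoacetate with 9 (NaH, DMF) should give ethyl (5E)-2-(diethoxyphosphoryl)-6-methyl-8-(2,6,6-trimethylcyclohex-1-en-1-yl)oct-5-enoate F2. Horner–Wadsworth–Emmons reaction with aqueous formaldehyde (K2CO3) should give the 2-methylidene ester F3, and LiOH the 2-methylidene acid F4.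
   - Alcohol part: Brown allylation of 13 with the B-allyldiisopinocampheylborane antipode matched to the anti (Felkin) adduct should give (1R)-1-[(4S)-2,2-dimethyl-1,3-dioxolan-4-yl]but-3-en-1-ol F1, which sets C4 by reagent and substrate control.
   - Union: Steglich esterification of F1 with F4 should give the diene ester F5, and second-generation Grubbs catalyst (toluene, 80 °C) should close the trisubstituted C6=C7 alkene with loss of ethylene to give 16.

2. Step 12.
   - What may go wrong: the amine base may enolise the α-acyloxy ketone towards C4 or deprotonate the butenolide at its γ-position, which would erode the C4 configuration.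
   - Fallback, setting out from 19 and returning at 24: the ring would be closed by a neutral intramolecular Wittig reaction instead.
   - The C4 hydroxyl of 19 would be protected as its 4-methoxybenzyl ether F6 (4-methoxybenzyl trichloroacetimidate, cat. PPTS) and the acetonide hydrolysed to the diol F7 (aq. AcOH).
   - The primary hydroxyl would be silylated to the tert-butyldimethylsilyl ether F8 (TBSCl, imidazole) and the C3 alcohol oxidised with Dess–Martin periodinane to the α-alkoxy ketone F9.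
   - DDQ would remove the benzyl ether to give the α-hydroxy ketone F10. Heating F10 with (triphenylphosphoranylidene)ketene, Ph3P=C=C=O, in toluene at 80 °C should acylate the hydroxyl and close the butenolide to give 24.
   - No ester sits beside the diol on this path, so the acyl-shift hazard of step 9 is avoided as well.

3. Step 4.
   - What may go wrong: the homoallylic iodide has allylic β-hydrogens and may undergo E2 elimination to a diene with the basic dienolate. Some γ-alkylation or double alkylation may also occur.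
   - Fallback, setting out from 9 and returning at 12: the polarity would be reversed.
   - Mg in THF should convert 9 into the Grignard reagent [(3E)-4-methyl-6-(2,6,6-trimethylcyclohex-1-en-1-yl)hex-3-en-1-yl]magnesium iodide F11.
   - CuBr·SMe2-catalysed SN2′ substitution of methyl (2E)-4-bromobut-2-enoate by F11 (CH2Cl2/THF, −78 °C) should deliver the alkyl group to the α-carbon and shift the alkene into the vinyl position, giving racemic 12 without any strongly basic enolate.

**Further compounds**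

F1 | step 5 | (1R)-1-[(4S)-2,2-dimethyl-1,3-dioxolan-4-yl]but-3-en-1-ol | C=CC[C@@H](O)[C@@H]1COC(C)(C)O1
F2 | step 5 | ethyl (5E)-2-(diethoxyphosphoryl)-6-methyl-8-(2,6,6-trimethylcyclohex-1-en-1-yl)oct-5-enoate, racemic | CCOC(=O)C(CC/C=C(\C)CCC1=C(C)CCCC1(C)C)P(=O)(OCC)OCC
F3 | step 5 | ethyl (5E)-6-methyl-2-methylidene-8-(2,6,6-trimethylcyclohex-1-en-1-yl)oct-5-enoate | CCOC(=O)C(=C)CC/C=C(\C)CCC1=C(C)CCCC1(C)C
F4 | step 5 | (5E)-6-methyl-2-methylidene-8-(2,6,6-trimethylcyclohex-1-en-1-yl)oct-5-enoic acid | OC(=O)C(=C)CC/C=C(\C)CCC1=C(C)CCCC1(C)C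
F5 | step 5 | (1R)-1-[(4S)-2,2-dimethyl-1,3-dioxolan-4-yl]but-3-en-1-yl (5E)-6-methyl-2-methylidene-8-(2,6,6-trimethylcyclohex-1-en-1-yl)oct-5-enoate | C=CC[C@@H](OC(=O)C(=C)CC/C=C(\C)CCC1=C(C)CCCC1(C)C)[C@@H]1COC(C)(C)O1
F6 | step 12 | 4-methoxybenzyl ether of 19 at the C4 oxygen | CC(C)(C)[Si](OC/C(CC/C=C(\C)CCC1=C(C)CCCC1(C)C)=C\C[C@@H](OCc1ccc(OC)cc1)[C@@H]1COC(C)(C)O1)(c1ccccc1)c1ccccc1
F7 | step 12 | (2S,3R,5Z,9E)-6-{[tert-butyl(diphenyl)silyl]oxymethyl}-3-[(4-methoxybenzyl)oxy]-10-methyl-12-(2,6,6-trimethylcyclohex-1-en-1-yl)dodeca-5,9-diene-1,2-diol | CC(C)(C)[Si](OC/C(CC/C=C(\C)CCC1=C(C)CCCC1(C)C)=C\C[C@@H](OCc1ccc(OC)cc1)[C@@H](O)CO)(c1ccccc1)c1ccccc1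
F8 | step 12 | (2S,3R,5Z,9E)-1-{[tert-butyl(dimethyl)silyl]oxy}-6-{[tert-butyl(diphenyl)silyl]oxymethyl}-3-[(4-methoxybenzyl)oxy]-10-methyl-12-(2,6,6-trimethylcyclohex-1-en-1-yl)dodeca-5,9-dien-2-ol | CC(C)(C)[Si](OC/C(CC/C=C(\C)CCC1=C(C)CCCC1(C)C)=C\C[C@@H](OCc1ccc(OC)cc1)[C@@H](O)CO[Si](C)(C)C(C)(C)C)(c1ccccc1)c1ccccc1
F9 | step 12 | (3R,5Z,9E)-1-{[tert-butyl(dimethyl)silyl]oxy}-6-{[tert-butyl(diphenyl)silyl]oxymethyl}-3-[(4-methoxybenzyl)oxy]-10-methyl-12-(2,6,6-trimethylcyclohex-1-en-1-yl)dodeca-5,9-dien-2-one | CC(C)(C)[Si](OC/C(CC/C=C(\C)CCC1=C(C)CCCC1(C)C)=C\C[C@@H](OCc1ccc(OC)cc1)C(=O)CO[Si](C)(C)C(C)(C)C)(c1ccccc1)c1ccccc1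
F10 | step 12 | (3R,5Z,9E)-1-{[tert-butyl(dimethyl)silyl]oxy}-6-{[tert-butyl(diphenyl)silyl]oxymethyl}-3-hydroxy-10-methyl-12-(2,6,6-trimethylcyclohex-1-en-1-yl)dodeca-5,9-dien-2-one | CC(C)(C)[Si](OC/C(CC/C=C(\C)CCC1=C(C)CCCC1(C)C)=C\C[C@@H](O)C(=O)CO[Si](C)(C)C(C)(C)C)(c1ccccc1)c1ccccc1
F11 | step 4 | [(3E)-4-methyl-6-(2,6,6-trimethylcyclohex-1-en-1-yl)hex-3-en-1-yl]magnesium iodide | I[Mg]CC/C=C(\C)CCC1=C(C)CCCC1(C)C
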